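Two questions stand for each of two flasks, teal and amber: which form holds most of the substrate at the end, and how much. Both start from 16 mM of substrate, and amber runs longer.

| flask | substrate | remark | time |
|---|---|---|---|
| elm | 22 mM | run made earlier |  |
| oak | 35 mM | run made earlier |  |
| teal | 16 mM |  | 30 min |
| amber | 16 mM |  | 40 min |

| run | time / min | target / % | intermediate C / % | intermediate B / % | substrate / % |
|---|---|---|---|---|---|
| elm | 2.00 | 0 | 25 | 4 | 62 |
| elm | 4.00 | 1 | 25 | 6 | 60 |
| elm | 6.00 | 0 | 23 | 9 | 55 |
| elm | 12.0 | 4 | 21 | 25 | 45 |
| elm | 25.0 | 12 | 12 | 42 | 24 |
| oak | 2.00 | 0 | 29 | 2 | 62 |
| oak | 6.00 | 1 | 27 | 12 | 54 |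
| oak | 12.0 | 1 | 21 | 23 | 45 |
| oak | 15.0 | 7 | 17 | 29 | 41 |
| oak | 25.0 | 15 | 11 | 44 | 30 |

(scatter of a reading: 1.5 percentage points)

- which of these there is most of at the end, counted by the substrate in it, teal (substrate / intermediate C / target / intermediate B)
- which of these there is most of at the end, counted by the substrate in it, amber (substrate / intermediate C / target / intermediate B)
- final amount of the leader among these, as a percentage of the substrate charged, in teal
- final amount of the leader among these, as a percentage of the substrate charged, in amber

- the analysis behind the earlier runs scatters by 1.5 percentage points, standard deviation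
- a reading of target is of its free form alone

The zero of my scale is the purely first-order case, where percent curves do not depend on the charge. At 12.0 min substrate reads 45% in elm and 45% in oak, from 22 mM and 35 mM, so I take the two runs as one curve and carry it down to 16 mM.

Intermediate C appears at once and then falls in step with substrate, so I count both as one pool, a pre-equilibrium. Averaged over elm and oak, the pool falls from 89.0% at 2.00 min to 38.5% at 25.0 min. That gives 0.0364 /min, the drain constant: the fraction of the pool leaving per minute. From a full pool it leaves 33.5% at teal's 30 min and 23.3% at amber's 40 min.

I let intermediate B gain what the pool loses and lose to target. Target's rise from 12.0 min to 25.0 min in both runs, set against the intermediate B present, gives a loss constant of 0.0253 /min. With 43.0% of intermediate B at 25.0 min, I reckon a gain of 0.0147 /min as a fraction of the charge, more than the loss of 0.0109 /min. Carried over the 5.00 min to teal's time, that net gain gives 44.9%. By amber's time my reckoned gain is down to 0.00848 /min, less than at 25.0 min, so I hold amber at about the same figure. Target reaches about 30.5% in amber, less than that, and teal's whole pool is less too, so intermediate B leads in both flasks.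

The weak link is the loss constant, a difference of readings that scatter by 1.5 percentage points. Reforged from oak between 15.0 min and 25.0 min, it is 0.0219 /min, and my figure for teal moves to 45.6%. I commit to about 44.9% in both flasks.

The forecast also names intermediate B for teal and intermediate B for amber, at 45% and 46%: “B leads in both runs”.

The flask gives intermediate B at 42.6% in teal and intermediate B at 44.5% in amber.

    intermediate B ⇌ target (K = 1.90, k = 0.0300 /min)
    target ⇌ isomer of the product (K = 0.180, k = 0.270 /min)
    substrate ⇌ intermediate C (K = 0.440, k = 1.40 /min)
    intermediate A → intermediate B (k = 0.290 /min)
    substrate → intermediate A (k = 0.0540 /min)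

What leaves the pool passes through intermediate A, of which amber holds 3.31% at 40.0 min. The drain constant gave amber a pool of 23.3%, and amber holds 22.4%. Read at 1.5 h, the same flask has a reckoned pool of 3.78% and holds 3.45%. There the leader has changed: target stands at 50.5%, more than intermediate B at 36.5%.

The earlier runs and the new flask are simulated with constants of no real substance, and the scatter is random.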